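**Retrosynthetic overview**

- The 3-formyl group is traced back to a 3-methyl group (DDQ oxidation) and the C2 bromine to electrophilic bromination. Both go back to 5,6-dibromo-1,3-dimethylindole.
- The strategy rests on the C2=C3 bond of the pyrrole ring (N1, C2, C3, C3a, C7a). C2 (on N1) and C3 (on C3a) are both drawn as carbonyl carbons: an N-formyl group and an acetyl group on neighbouring carbons of a 4,5-dibromobenzene ring.
- The precursor N-(2-acetyl-4,5-dibromophenyl)-N-methylformamide is closed by low-valent titanium, which couples the two carbonyl carbons and removes both oxygens.
- The precursor comes from 3,4-dibromoaniline: ortho-acylation with acetonitrile at the ortho carbon not flanked by bromine (this fixes the 5,6-dibromo pattern), then N-formylation and N-methylation.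
- Ring order: the benzene ring is bought with both bromines in place; the pyrrole ring is the only ring formed.

Key step: step 4

Remark: the target has no stereocentre and no stereogenic double bond. The only stereocentres in the route are the two sp3 carbons of the transient titanium diolate in the key step, and they are flattened in that same step.

**Route**

Step 1
Reactants: 1 3,4-dibromoaniline; 2 acetonitrile
Product: 4 1-(2-amino-4,5-dibromophenyl)ethan-1-one, via ketimine 3 (not isolated)
Conditions: BCl3 (1.1 equiv), ClCH2CH2Cl, 0 °C; MeCN (3 equiv), AlCl3 (1.1 equiv), reflux; then 2 M HCl, 80 °C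
Reagents that add atoms: acetonitrile (CC#N); water (O)
Why: Sugasawa ortho-acylation, in which boron bound to the aniline nitrogen delivers the AlCl3-activated nitrile to an ortho carbon through a six-membered chelate, should act at C6 because C2 is flanked by bromine, and hot aqueous acid then hydrolyses the boron-bound ketimine 3 to the ketone.

Step 2
Reactants: 4 1-(2-amino-4,5-dibromophenyl)ethan-1-one
Product: 5 N-(2-acetyl-4,5-dibromophenyl)formamide
Conditions: HCO2H/Ac2O (premixed at 55 °C, then cooled), THF, 0 °C to rt
Reagents that add atoms: acetic formic anhydride (CC(=O)OC=O), made in the flask from formic acid (OC=O) and acetic anhydride (CC(=O)OC(C)=O)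
Why: N-formylation with a mixed anhydride should succeed on this weakly nucleophilic ortho-acyl aniline because acetic formic anhydride transfers its more electrophilic formyl group far faster than formic acid alone.

Step 3
Reactants: 5 N-(2-acetyl-4,5-dibromophenyl)formamide; 6 iodomethane
Product: 7 N-(2-acetyl-4,5-dibromophenyl)-N-methylformamide
Conditions: MeI (1.5 equiv), Cs2CO3 (1.2 equiv), DMF, 0 °C to rt
Reagents that add atoms: iodomethane (CI)
Why: N-alkylation of an anilide by SN2 should be clean because Cs2CO3 deprotonates the acidic formanilide N–H but not the methyl ketone, so that Camps-type aldol closure onto the formyl group does not start.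

Step 4
Reactants: 7 N-(2-acetyl-4,5-dibromophenyl)-N-methylformamide
Product: 9 5,6-dibromo-1,3-dimethyl-1H-indole, via titanium 2,3-diolate 8 (not isolated)
Conditions: TiCl3 (3 equiv), Zn dust (6 equiv), DME, reflux 1 h; then 7 in DME added over 1 h at reflux, 30 min more; cooled, filtered through silica
Reagents that add atoms: none
Why: Zinc reduces TiCl3 to a low-valent titanium surface that passes one electron to the aryl ketone of 7, and the titanium-bound ketyl carbon (the future C3) adds to the formamide carbonyl carbon (the future C2) held beside it on N1; a second electron gives the chelated cis-2,3-diolate 8, from which titanium strips both oxygens as strong Ti–O bonds while the ring gains indole aromaticity. The closest known reaction type is the McMurry-type reductive coupling of ortho-acyl anilides, the Fürstner indole synthesis, which accepts formamides and N-alkyl amides. The pyrrole ring (N1, C2, C3, C3a, C7a) closes in a 5-exo-trig mode, the formyl oxygen staying outside the new ring. No stereocentre remains in 9, because the two sp3 carbons of 8 become the C2=C3 double bond. The step needs chemoselectivity for intramolecular keto-amide coupling over pinacol dimerisation of the ketone and over reductive cleavage of the two C–Br bonds: the ortho placement of the two carbonyl groups makes ring closure the fastest path, slow addition keeps the ketyl concentration low, and a short reflux with early quench limits contact of the aryl bromides with the reductant.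

Step 5
Reactants: 9 5,6-dibromo-1,3-dimethyl-1H-indole
Product: 10 2,5,6-tribromo-1,3-dimethyl-1H-indole
Conditions: NBS (1.05 equiv), CH2Cl2, 0 °C to rt, dark
Reagents that add atoms: N-bromosuccinimide (O=C1CCC(=O)N1Br)
Why: Electrophilic bromination of a 3-substituted N-alkylindole should place bromine at C2, since attack at the enamine carbon C3 gives a 3-bromoindolenine that passes bromine to C2 and loses H-2, while the two benzo bromines deactivate C4 and C7 and the absence of light and initiator suppresses side-chain bromination.

Step 6
Reactants: 10 2,5,6-tribromo-1,3-dimethyl-1H-indole
Product: 12 2,5,6-tribromo-1-methyl-1H-indole-3-carbaldehyde, via indol-3-ylmethanol 11 (not isolated)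
Conditions: DDQ (2.2 equiv), THF/H2O 9:1, 0 °C to rt
Reagents that add atoms: water (O)
Why: DDQ oxidation of the C3 side chain of an indole should work because hydride loss from the 3-methyl group gives an N-methyl-3-methyleneindoleninium ion that water traps as alcohol 11, and a second DDQ oxidises this alcohol to the aldehyde, a vinylogous formamide that resists further oxidation.

**Compound list**

1 | 3,4-dibromoaniline | Nc1ccc(Br)c(Br)c1 | starting material
2 | acetonitrile | CC#N | starting material
3 | 1-(2-amino-4,5-dibromophenyl)ethan-1-imine, held as its boron chelate, drawn as the free ketimine, not isolated | CC(=N)c1cc(Br)c(Br)cc1N | intermediate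
4 | 1-(2-amino-4,5-dibromophenyl)ethan-1-one | CC(=O)c1cc(Br)c(Br)cc1N | intermediate
5 | N-(2-acetyl-4,5-dibromophenyl)formamide | CC(=O)c1cc(Br)c(Br)cc1NC=O | intermediate
6 | iodomethane | CI | starting material
7 | N-(2-acetyl-4,5-dibromophenyl)-N-methylformamide | CC(=O)c1cc(Br)c(Br)cc1N(C)C=O | intermediate
8 | cis-5,6-dibromo-1,3-dimethylindoline-2,3-diolate, drawn as the dichloro chelate on one tetravalent titanium centre, racemic with one enantiomer drawn, not isolated | C[C@@]12O[Ti](Cl)(Cl)O[C@@H]1N(C)c1cc(Br)c(Br)cc12 | intermediate
9 | 5,6-dibromo-1,3-dimethyl-1H-indole | Cc1cn(C)c2cc(Br)c(Br)cc12 | intermediate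
10 | 2,5,6-tribromo-1,3-dimethyl-1H-indole | Cc1c(Br)n(C)c2cc(Br)c(Br)cc12 | intermediate
11 | (2,5,6-tribromo-1-methyl-1H-indol-3-yl)methanol, not isolated | Cn1c(Br)c(CO)c2cc(Br)c(Br)cc21 | intermediate
12 | 2,5,6-tribromo-1-methyl-1H-indole-3-carbaldehyde | Cn1c(Br)c(C=O)c2cc(Br)c(Br)cc21 | target

**Step count and risks**

Total step count: 6. Longest linear sequence: 6 steps, from 3,4-dibromoaniline 1.

Steps most likely to fail:

1. Step 4 (key step). The titanium reductant may cleave the C–Br bonds, and intermolecular pinacol coupling of the ketone may outrun ring closure. The fallback sets out from 4 and comes back at 9, and brings in C2 as a nucleophilic ylide carbon, so no reductant meets the aryl bromides. Wittig methoxymethylenation of the ketone of 4 with the ylide from (methoxymethyl)triphenylphosphonium chloride and KOtBu (THF, 0 °C to rt, excess ylide to allow for the NH2 group) should give 4,5-dibromo-2-(1-methoxyprop-1-en-2-yl)aniline F1 as an E/Z mixture. Aqueous HCl in THF should protonate the enol ether, the aniline nitrogen should close onto the oxocarbenium carbon, and loss of methanol should give 5,6-dibromo-3-methyl-1H-indole F2. NaH and iodomethane 6 in DMF at 0 °C should then methylate N1 of F2 to give 9.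

2. Step 6. Hydride transfer from the electron-poor tribromoindole to DDQ may be slow, and water may attack C2 of the cationic intermediate with loss of the C2 bromine. The fallback sets out from 10 and comes back at 12, and uses a radical path in place of hydride abstraction. Wohl–Ziegler bromination (NBS, catalytic AIBN, PhCF3, reflux) should brominate the 3-methyl group, now that C2 is blocked, to give 2,5,6-tribromo-3-(bromomethyl)-1-methyl-1H-indole F3, used crude. Kornblum oxidation (DMSO, NaHCO3, rt to 50 °C) should then convert the bromomethyl group into the aldehyde of 12.

3. Step 1. The doubly brominated aniline may acylate with low conversion, and hot AlCl3 may cause migration or loss of bromine. The fallback sets out from 1 and comes back at 4, and replaces the Friedel–Crafts-type acylation by a cross-coupling. Iodination with N-iodosuccinimide (MeCN, catalytic TFA, rt) should go to the unhindered ortho carbon, the para position being blocked, and give 4,5-dibromo-2-iodoaniline F4. Stille coupling with tributyl(1-ethoxyvinyl)stannane (Pd(PPh3)4, a zerovalent palladium catalyst, toluene, 90 °C) should react at the C–I bond in preference to the C–Br bonds and give 4,5-dibromo-2-(1-ethoxyvinyl)aniline F5. Hydrolysis of the enol ether with 1 M HCl in THF at rt should give 4.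

Further compounds
F1 | step 4 | 4,5-dibromo-2-(1-methoxyprop-1-en-2-yl)aniline, E/Z mixture | COC=C(C)c1cc(Br)c(Br)cc1N
F2 | step 4 | 5,6-dibromo-3-methyl-1H-indole | Cc1c[nH]c2cc(Br)c(Br)cc12
F3 | step 6 | 2,5,6-tribromo-3-(bromomethyl)-1-methyl-1H-indole | Cn1c(Br)c(CBr)c2cc(Br)c(Br)cc21
F4 | step 1 | 4,5-dibromo-2-iodoaniline | Nc1cc(Br)c(Br)cc1I
F5 | step 1 | 4,5-dibromo-2-(1-ethoxyvinyl)aniline | CCOC(=C)c1cc(Br)c(Br)cc1N
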